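**Strategy.** C3 with its oxygen, C2, the enal α-carbon and the formyl carbon of the target trace a γ-butyrolactone that must be cis-fused to ring B (the dihydrofuran). The plan therefore cuts only O1–C2: in (S)-5-(5-bromo-2-hydroxyphenyl)furan-2(5H)-one the ortho phenol adds to the butenolide β-carbon, closing ring B and relaying the benzylic centre (C3) to C2 in one operation. The butenolide is built from 5-bromosalicylaldehyde by vinylation, Sharpless kinetic resolution, acryloylation and ring-closing metathesis. The lactone is then methylenated and reduced, its two hydroxyls are differentiated, the bromide becomes the (S)-senecioyloxyethyl arm, and a final allylic oxidation unveils the enal.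

Key step: step 7

Remark: atom labels follow 2,3-dihydrobenzofuran numbering (O1, C2, C3, C3a, C4 to C7, C7a). The target SMILES is read as (2R,3R), with the C2 and C3 substituents cis, and an (S) carbinol centre in the C5 side chain.

**Step 1**
Reactants: 1 5-bromosalicylaldehyde; 2 triisopropylsilyl chloride
Product: 3 5-bromo-2-(triisopropylsilyloxy)benzaldehyde
Conditions: imidazole, DMF, rt
Reagents that add atoms: triisopropylsilyl chloride, CC(C)[Si](Cl)(C(C)C)C(C)C
Why: Imidazole-promoted O-silylation of the phenol is routine, and the bulky triisopropylsilyl group is chosen because it resists transfer to a neighbouring benzylic alkoxide in step 2 yet is still removed by buffered fluoride.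

**Step 2**
Reactants: 3 5-bromo-2-(triisopropylsilyloxy)benzaldehyde; 4 vinylmagnesium bromide
Product: 5 rac-1-[5-bromo-2-(triisopropylsilyloxy)phenyl]prop-2-en-1-ol
Conditions: CH2=CHMgBr (1.2 equiv), THF, −78 °C; aq. NH4Cl at −78 °C
Reagents that add atoms: vinylmagnesium bromide, C=C[Mg]Br
Why: Grignard 1,2-addition to the aldehyde gives the racemic aryl vinyl carbinol, and addition and quench at low temperature keep the silyl group on the phenol oxygen.

**Step 3**
Reactants: 5 rac-1-[5-bromo-2-(triisopropylsilyloxy)phenyl]prop-2-en-1-ol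
Product: 6 (S)-1-[5-bromo-2-(triisopropylsilyloxy)phenyl]prop-2-en-1-ol
Conditions: Ti(OiPr)4, L-(+)-diisopropyl tartrate, t-BuOOH (0.6 equiv, anhydrous), 4 Å molecular sieves, CH2Cl2, −20 °C
Reagents that add atoms: none
Why: In this Sharpless kinetic resolution the Ti(OiPr)4/L-(+)-tartrate system should epoxidise the (R)-carbinol, whose aryl group lies on the face away from oxygen delivery, much faster, so the unreacted (S)-alcohol is recovered enantioenriched once conversion passes one half and is separated from the polar epoxy alcohol by chromatography.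

**Step 4**
Reactants: 6 (S)-1-[5-bromo-2-(triisopropylsilyloxy)phenyl]prop-2-en-1-ol; 7 acryloyl chloride
Product: 8 (S)-1-[5-bromo-2-(triisopropylsilyloxy)phenyl]prop-2-en-1-yl acrylate
Conditions: Et3N, DMAP (cat.), CH2Cl2, −20 → 0 °C
Reagents that add atoms: acryloyl chloride, C=CC(Cl)=O
Why: DMAP-catalysed O-acylation with the acid chloride leaves the carbinol configuration untouched, and the low temperature suppresses acrylate polymerisation and allylic transposition.

**Step 5**
Reactants: 8 (S)-1-[5-bromo-2-(triisopropylsilyloxy)phenyl]prop-2-en-1-yl acrylate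
Product: 9 (S)-5-[5-bromo-2-(triisopropylsilyloxy)phenyl]furan-2(5H)-one
Conditions: second-generation Grubbs catalyst RuCl2(=CHPh)(PCy3)(H2IMes) (5 mol%), CH2Cl2 (0.01 M), reflux
Reagents that add atoms: none
Why: Ring-closing metathesis of the allyl acrylate closes the butenolide with loss of ethylene under neutral conditions that do not touch the stereocentre, the electron-poor acrylate calling for the N-heterocyclic carbene catalyst and high dilution.

**Step 6**
Reactants: 9 (S)-5-[5-bromo-2-(triisopropylsilyloxy)phenyl]furan-2(5H)-one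
Product: 10 (S)-5-(5-bromo-2-hydroxyphenyl)furan-2(5H)-one
Conditions: Bu4NF (1.1 equiv), AcOH (1.5 equiv), THF, 0 °C
Reagents that add atoms: none
Why: Fluoride cleaves the aryl silyl ether quickly while acetic acid keeps the liberated phenol protonated, so the base-sensitive γ-hydrogen of the butenolide is not disturbed, and any phenol that already cyclises converges on 11.

**Step 7**
Reactants: 10 (S)-5-(5-bromo-2-hydroxyphenyl)furan-2(5H)-one
Product: 11 (3aR,8bR)-7-bromo-3a,8b-dihydrofuro[3,2-b]benzofuran-2(3H)-one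
Conditions: Et3N (0.1 equiv), CH2Cl2, −20 → 0 °C; AcOH quench
Reagents that add atoms: none
Why: Triethylamine reversibly deprotonates the phenol, which is far more acidic and ionises faster than the γ C–H; the phenoxide adds in conjugate fashion to the β-carbon of the butenolide and the lactone enolate is protonated by the ammonium ion, so the base is catalytic. The closest known reaction type is the intramolecular oxa-Michael addition of phenols and alcohols to butenolides and enoates. Ring B is closed in the 5-exo-trig mode by formation of O1–C2. The new stereocentre C2 is set by the existing benzylic centre C3: the tether reaches the β-carbon only from the face that carries the aryl group, and two five-membered rings sharing C2–C3 can only be cis-fused, which gives (3aR,8bR). The step needs O–H over γ C–H deprotonation, secured by the acidity of the 4-bromophenol, the substoichiometric weak base, the low temperature and an acidic quench at full conversion; once the ring is closed, C3 is no longer vinylogously acidic.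

**Step 8**
Reactants: 11 (3aR,8bR)-7-bromo-3a,8b-dihydrofuro[3,2-b]benzofuran-2(3H)-one; 12 N,N-dimethylmethyleneiminium iodide (Eschenmoser's salt)
Product: 15 (3aR,8bR)-7-bromo-3-methylene-3a,8b-dihydrofuro[3,2-b]benzofuran-2(3H)-one, via Mannich base 13 (not isolated), via trimethylammonium iodide 14 (not isolated)
Conditions: LiN(SiMe3)2 (1.05 equiv), THF, −78 °C; CH2=NMe2+ I−, −78 → 0 °C; MeI, MeOH, rt; aq. NaHCO3, CH2Cl2, rt
Reagents that add atoms: N,N-dimethylmethyleneiminium iodide, C=[N+](C)C.[I-]
Why: Mannich reaction of the lactone enolate with the iminium salt on the convex face, exhaustive methylation and Hofmann-type elimination is the standard α-methylenation of γ-lactones; one equivalent of base and trapping at −78 °C keep loss of the β-aryloxide small, and any reversible opening can only re-close to the same cis-fused lactone.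

**Step 9**
Reactants: 15 (3aR,8bR)-7-bromo-3-methylene-3a,8b-dihydrofuro[3,2-b]benzofuran-2(3H)-one
Product: 16 (2R,3R)-5-bromo-2-(3-hydroxyprop-1-en-2-yl)-2,3-dihydrobenzofuran-3-ol
Conditions: i-Bu2AlH (4 equiv), CH2Cl2, −78 → 0 °C; aq. KNaC4H4O6 (potassium sodium tartrate)
Reagents that add atoms: none
Why: Excess i-Bu2AlH reduces the α-methylene lactone by 1,2-hydride addition through the lactol to the allylic 1,4-diol without touching the aryl bromide, the exocyclic alkene or the two stereocentres.

**Step 10**
Reactants: 16 (2R,3R)-5-bromo-2-(3-hydroxyprop-1-en-2-yl)-2,3-dihydrobenzofuran-3-ol; 17 tert-butyl(chloro)diphenylsilane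
Product: 18 (2R,3R)-5-bromo-2-[3-(tert-butyldiphenylsilyloxy)prop-1-en-2-yl]-2,3-dihydrobenzofuran-3-ol
Conditions: imidazole, CH2Cl2, 0 °C
Reagents that add atoms: tert-butyl(chloro)diphenylsilane, CC(C)(C)[Si](Cl)(c1ccccc1)c1ccccc1
Why: Silylation with a bulky chlorosilane is strongly selective for the unhindered primary allylic hydroxyl over the secondary benzylic C3 hydroxyl flanked by the cis C2 substituent, and the tert-butyldiphenylsilyl ether survives the acidic hydrolysis in step 12.

**Step 11**
Reactants: 18 (2R,3R)-5-bromo-2-[3-(tert-butyldiphenylsilyloxy)prop-1-en-2-yl]-2,3-dihydrobenzofuran-3-ol; 19 3-methylbutanoyl chloride (isovaleryl chloride)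
Product: 20 (2R,3R)-5-bromo-2-[3-(tert-butyldiphenylsilyloxy)prop-1-en-2-yl]-2,3-dihydrobenzofuran-3-yl 3-methylbutanoate
Conditions: pyridine, DMAP (0.1 equiv), CH2Cl2, 0 °C → rt
Reagents that add atoms: 3-methylbutanoyl chloride, CC(C)CC(Cl)=O
Why: DMAP-catalysed acylation of the remaining secondary alcohol installs the isovalerate with retention at C3, the mild base avoiding elimination towards the benzofuran.

**Step 12**
Reactants: 20 (2R,3R)-5-bromo-2-[3-(tert-butyldiphenylsilyloxy)prop-1-en-2-yl]-2,3-dihydrobenzofuran-3-yl 3-methylbutanoate; 21 tributyl(1-ethoxyvinyl)stannane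
Product: 23 (2R,3R)-5-acetyl-2-[3-(tert-butyldiphenylsilyloxy)prop-1-en-2-yl]-2,3-dihydrobenzofuran-3-yl 3-methylbutanoate, via 1-ethoxyvinyl arene 22 (not isolated)
Conditions: Pd(P(t-Bu)3)2 (5 mol%), CsF (2.2 equiv), 1,4-dioxane, rt → 40 °C; then 1 M HCl, THF, 0 °C, 15 min
Reagents that add atoms: tributyl(1-ethoxyvinyl)stannane, CCCC[Sn](CCCC)(CCCC)C(=C)OCC; water, O
Why: Stille cross-coupling of the aryl bromide with the acetyl-anion equivalent and mild acid hydrolysis of the enol ether give the aryl methyl ketone, the bulky electron-rich phosphine allowing oxidative addition into C–Br near room temperature, where the allylic aryl ether at C2 and the benzylic ester at C3 should not be ionised.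

**Step 13**
Reactants: 23 (2R,3R)-5-acetyl-2-[3-(tert-butyldiphenylsilyloxy)prop-1-en-2-yl]-2,3-dihydrobenzofuran-3-yl 3-methylbutanoate
Product: 24 (2R,3R)-2-[3-(tert-butyldiphenylsilyloxy)prop-1-en-2-yl]-5-[(1S)-1-hydroxyethyl]-2,3-dihydrobenzofuran-3-yl 3-methylbutanoate
Conditions: RuCl[(S,S)-TsDPEN](p-cymene) (2 mol%), HCO2H/Et3N (5:2), EtOAc, rt
Reagents that add atoms: none
Why: Noyori asymmetric transfer hydrogenation with the (S,S)-configured catalyst delivers hydride to the ketone face that gives the (S)-1-arylethanol, as it does for acetophenone, while formic acid–triethylamine leaves the ester, the silyl ether and the isolated alkene untouched.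

**Step 14**
Reactants: 24 (2R,3R)-2-[3-(tert-butyldiphenylsilyloxy)prop-1-en-2-yl]-5-[(1S)-1-hydroxyethyl]-2,3-dihydrobenzofuran-3-yl 3-methylbutanoate; 25 3-methylbut-2-enoic acid (senecioic acid)
Product: 26 (2R,3R)-2-[3-(tert-butyldiphenylsilyloxy)prop-1-en-2-yl]-5-[(1S)-1-(3-methylbut-2-enoyloxy)ethyl]-2,3-dihydrobenzofuran-3-yl 3-methylbutanoate
Conditions: DCC (1.5 equiv), DMAP (0.2 equiv), CH2Cl2, 0 °C → rt
Reagents that add atoms: 3-methylbut-2-enoic acid, CC(C)=CC(=O)O
Why: Steglich esterification acylates the carbinol oxygen, so the (S) configuration is retained, and the carbodiimide method avoids the ketene pathway by which senecioyl chloride and amine bases deconjugate the ester.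

**Step 15**
Reactants: 26 (2R,3R)-2-[3-(tert-butyldiphenylsilyloxy)prop-1-en-2-yl]-5-[(1S)-1-(3-methylbut-2-enoyloxy)ethyl]-2,3-dihydrobenzofuran-3-yl 3-methylbutanoate
Product: 27 (2R,3R)-2-(3-hydroxyprop-1-en-2-yl)-5-[(1S)-1-(3-methylbut-2-enoyloxy)ethyl]-2,3-dihydrobenzofuran-3-yl 3-methylbutanoate
Conditions: HF·pyridine, pyridine, THF, 0 °C → rt
Reagents that add atoms: none
Why: Pyridine-buffered hydrogen fluoride removes the silyl ether without base, so neither acyl migration from the C3 ester to the freed primary hydroxyl nor elimination is triggered.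

**Step 16**
Reactants: 27 (2R,3R)-2-(3-hydroxyprop-1-en-2-yl)-5-[(1S)-1-(3-methylbut-2-enoyloxy)ethyl]-2,3-dihydrobenzofuran-3-yl 3-methylbutanoate
Product: 28 (2R,3R)-5-[(1S)-1-(3-methylbut-2-enoyloxy)ethyl]-2-(3-oxoprop-1-en-2-yl)-2,3-dihydrobenzofuran-3-yl 3-methylbutanoate (CNP0325942.1)
Conditions: MnO2 (activated, 20 equiv), CH2Cl2, rt
Reagents that add atoms: none
Why: Activated MnO2 oxidises the primary allylic alcohol to the α-substituted acrolein under neutral heterogeneous conditions that leave both esters and all three stereocentres untouched, there being no other allylic or free benzylic alcohol to compete.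

**Compound list**
1 | 5-bromosalicylaldehyde | O=Cc1cc(Br)ccc1O | starting material
2 | triisopropylsilyl chloride | CC(C)[Si](Cl)(C(C)C)C(C)C | starting material
3 | 5-bromo-2-(triisopropylsilyloxy)benzaldehyde | O=Cc1cc(Br)ccc1O[Si](C(C)C)(C(C)C)C(C)C | intermediate
4 | vinylmagnesium bromide | C=C[Mg]Br | starting material
5 | rac-1-[5-bromo-2-(triisopropylsilyloxy)phenyl]prop-2-en-1-ol | C=CC(O)c1cc(Br)ccc1O[Si](C(C)C)(C(C)C)C(C)C | intermediate
6 | (S)-1-[5-bromo-2-(triisopropylsilyloxy)phenyl]prop-2-en-1-ol | C=C[C@H](O)c1cc(Br)ccc1O[Si](C(C)C)(C(C)C)C(C)C | intermediate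
7 | acryloyl chloride | C=CC(Cl)=O | starting material
8 | (S)-1-[5-bromo-2-(triisopropylsilyloxy)phenyl]prop-2-en-1-yl acrylate | C=C[C@H](OC(=O)C=C)c1cc(Br)ccc1O[Si](C(C)C)(C(C)C)C(C)C | intermediate
9 | (S)-5-[5-bromo-2-(triisopropylsilyloxy)phenyl]furan-2(5H)-one | O=C1C=C[C@H](O1)c1cc(Br)ccc1O[Si](C(C)C)(C(C)C)C(C)C | intermediate
10 | (S)-5-(5-bromo-2-hydroxyphenyl)furan-2(5H)-one | O=C1C=C[C@H](O1)c1cc(Br)ccc1O | intermediate
11 | (3aR,8bR)-7-bromo-3a,8b-dihydrofuro[3,2-b]benzofuran-2(3H)-one (cis-fused) | O=C1C[C@H]2Oc3ccc(Br)cc3[C@H]2O1 | intermediate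
12 | N,N-dimethylmethyleneiminium iodide (Eschenmoser's salt) | C=[N+](C)C.[I-] | starting material
13 | (3R,3aR,8bR)-7-bromo-3-[(dimethylamino)methyl]-3a,8b-dihydrofuro[3,2-b]benzofuran-2(3H)-one (Mannich base, not isolated) | O=C1[C@H](CN(C)C)[C@H]2Oc3ccc(Br)cc3[C@H]2O1 | intermediate
14 | [(3R,3aR,8bR)-7-bromo-2-oxo-2,3,3a,8b-tetrahydrofuro[3,2-b]benzofuran-3-yl]-N,N,N-trimethylmethanaminium iodide (not isolated) | O=C1[C@H](C[N+](C)(C)C)[C@H]2Oc3ccc(Br)cc3[C@H]2O1.[I-] | intermediate
15 | (3aR,8bR)-7-bromo-3-methylene-3a,8b-dihydrofuro[3,2-b]benzofuran-2(3H)-one | O=C1C(=C)[C@H]2Oc3ccc(Br)cc3[C@H]2O1 | intermediate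
16 | (2R,3R)-5-bromo-2-(3-hydroxyprop-1-en-2-yl)-2,3-dihydrobenzofuran-3-ol | C=C(CO)[C@H]1Oc2ccc(Br)cc2[C@H]1O | intermediate
17 | tert-butyl(chloro)diphenylsilane | CC(C)(C)[Si](Cl)(c1ccccc1)c1ccccc1 | starting material
18 | (2R,3R)-5-bromo-2-[3-(tert-butyldiphenylsilyloxy)prop-1-en-2-yl]-2,3-dihydrobenzofuran-3-ol | C=C(CO[Si](c1ccccc1)(c1ccccc1)C(C)(C)C)[C@H]1Oc2ccc(Br)cc2[C@H]1O | intermediate
19 | 3-methylbutanoyl chloride (isovaleryl chloride) | CC(C)CC(Cl)=O | starting material
20 | (2R,3R)-5-bromo-2-[3-(tert-butyldiphenylsilyloxy)prop-1-en-2-yl]-2,3-dihydrobenzofuran-3-yl 3-methylbutanoate | C=C(CO[Si](c1ccccc1)(c1ccccc1)C(C)(C)C)[C@H]1Oc2ccc(Br)cc2[C@H]1OC(=O)CC(C)C | intermediate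
21 | tributyl(1-ethoxyvinyl)stannane | CCCC[Sn](CCCC)(CCCC)C(=C)OCC | starting material
22 | (2R,3R)-2-[3-(tert-butyldiphenylsilyloxy)prop-1-en-2-yl]-5-(1-ethoxyvinyl)-2,3-dihydrobenzofuran-3-yl 3-methylbutanoate (not isolated) | C=C(CO[Si](c1ccccc1)(c1ccccc1)C(C)(C)C)[C@H]1Oc2ccc(C(=C)OCC)cc2[C@H]1OC(=O)CC(C)C | intermediate
23 | (2R,3R)-5-acetyl-2-[3-(tert-butyldiphenylsilyloxy)prop-1-en-2-yl]-2,3-dihydrobenzofuran-3-yl 3-methylbutanoate | C=C(CO[Si](c1ccccc1)(c1ccccc1)C(C)(C)C)[C@H]1Oc2ccc(C(C)=O)cc2[C@H]1OC(=O)CC(C)C | intermediate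
24 | (2R,3R)-2-[3-(tert-butyldiphenylsilyloxy)prop-1-en-2-yl]-5-[(1S)-1-hydroxyethyl]-2,3-dihydrobenzofuran-3-yl 3-methylbutanoate | C=C(CO[Si](c1ccccc1)(c1ccccc1)C(C)(C)C)[C@H]1Oc2ccc([C@H](C)O)cc2[C@H]1OC(=O)CC(C)C | intermediate
25 | 3-methylbut-2-enoic acid (senecioic acid) | CC(C)=CC(=O)O | starting material
26 | (2R,3R)-2-[3-(tert-butyldiphenylsilyloxy)prop-1-en-2-yl]-5-[(1S)-1-(3-methylbut-2-enoyloxy)ethyl]-2,3-dihydrobenzofuran-3-yl 3-methylbutanoate | C=C(CO[Si](c1ccccc1)(c1ccccc1)C(C)(C)C)[C@H]1Oc2ccc([C@H](C)OC(=O)C=C(C)C)cc2[C@H]1OC(=O)CC(C)C | intermediate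
27 | (2R,3R)-2-(3-hydroxyprop-1-en-2-yl)-5-[(1S)-1-(3-methylbut-2-enoyloxy)ethyl]-2,3-dihydrobenzofuran-3-yl 3-methylbutanoate | C=C(CO)[C@H]1Oc2ccc([C@H](C)OC(=O)C=C(C)C)cc2[C@H]1OC(=O)CC(C)C | intermediate
28 | (2R,3R)-5-[(1S)-1-(3-methylbut-2-enoyloxy)ethyl]-2-(3-oxoprop-1-en-2-yl)-2,3-dihydrobenzofuran-3-yl 3-methylbutanoate | C=C(C=O)[C@H]1Oc2ccc([C@H](C)OC(=O)C=C(C)C)cc2[C@H]1OC(=O)CC(C)C | target

**Step count and risks**

Total step count: 16. Longest linear sequence: 16 steps, from 1 to 28.

Steps most likely to fail: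

1. Step 7. Enantiomeric purity may be lost if deprotonation at the γ-carbon of the butenolide, or drift of the double bond to the achiral 2(3H)-furanone, competes with ring closure. The fallback avoids the base-labile butenolide and sets out from 6. Buffered desilylation (Bu4NF, AcOH, THF, 0 °C) should give (S)-4-bromo-2-(1-hydroxyprop-2-en-1-yl)phenol F1, which is used at once because ortho-hydroxybenzyl allylic alcohols dehydrate readily. Oxidative carbonylation (PdCl2 cat., CuCl2, NaOAc, AcOH, CO 1 atm, rt) then effects 5-exo oxypalladation of the vinyl group by the phenol, CO insertion and capture of the acyl-palladium species by the carbinol oxygen. This sequence is known for pent-4-ene-1,3-diols, can only lactonise when the C2 substituent and the carbinol oxygen are cis, and leaves the carbinol centre untouched. The fallback comes back to the route at 11.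

2. Step 8. The enolate may expel the β-aryloxide (retro-conjugate addition), which costs material and, if the opened butenolide is deprotonated again, enantiomeric purity; aminomethylation may also be incomplete. The fallback sets out from 11 and replaces the free enolate by a chelated β-keto-acid route. Carboxylation with MeOMgOCO2Me (methoxymagnesium methyl carbonate) in DMF at 125 °C and acidic work-up should give (3S,3aR,8bR)-7-bromo-2-oxo-2,3,3a,8b-tetrahydrofuro[3,2-b]benzofuran-3-carboxylic acid F2, epimerisable at C3 and drawn with the carboxyl group on the convex face. Decarboxylative Mannich methylenation (aq. HCHO, Et2NH, NaOAc, AcOH, rt then brief warming), as used on cis-fused bis-lactones that carry a β-acyloxy group, then comes back to the route at 15.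

3. Step 3. Epoxidation of a hindered, monosubstituted alkene may be slow or discriminate poorly between the enantiomers, so the recovered alcohol may fall short in enantiomeric purity, and half the material is lost in any case. The fallback sets out from 3 and builds the butenolide by catalytic asymmetric alkynylation in place of resolution and metathesis. Addition of methyl propiolate with Me2Zn and a ProPhenol ligand (toluene, 0 °C; the ligand antipode that delivers the (S)-carbinol, confirmed by Mosher ester analysis) should give methyl (S)-4-[5-bromo-2-(triisopropylsilyloxy)phenyl]-4-hydroxybut-2-ynoate F3. Semihydrogenation (H2, Pd/CaCO3 poisoned with Pb(OAc)2, quinoline, EtOAc) gives methyl (S,Z)-4-[5-bromo-2-(triisopropylsilyloxy)phenyl]-4-hydroxybut-2-enoate F4, which lactonises with catalytic pyridinium p-toluenesulfonate in toluene. The fallback comes back to the route at 9.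

**Further compounds**
F1 | step 7 | (S)-4-bromo-2-(1-hydroxyprop-2-en-1-yl)phenol | C=C[C@H](O)c1cc(Br)ccc1O
F2 | step 8 | (3S,3aR,8bR)-7-bromo-2-oxo-2,3,3a,8b-tetrahydrofuro[3,2-b]benzofuran-3-carboxylic acid | O=C1[C@H](C(=O)O)[C@H]2Oc3ccc(Br)cc3[C@H]2O1
F3 | step 3 | methyl (S)-4-[5-bromo-2-(triisopropylsilyloxy)phenyl]-4-hydroxybut-2-ynoate | COC(=O)C#C[C@H](O)c1cc(Br)ccc1O[Si](C(C)C)(C(C)C)C(C)C
F4 | step 3 | methyl (S,Z)-4-[5-bromo-2-(triisopropylsilyloxy)phenyl]-4-hydroxybut-2-enoate | COC(=O)/C=C\[C@H](O)c1cc(Br)ccc1O[Si](C(C)C)(C(C)C)C(C)C
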